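**Strategy.** The tetralin is cut at C4–C4a. In the target, C3 carries two CH2 groups, C4 bound to ring A and C9 bound to OH; they are read as the two CH2–O arms of an oxetan-3-yl group on C2, and C4a sits para to the C7 hydroxyl. One acid-promoted step lets that phenol ring open the oxetane through C4a (6-exo-tet), closing the carbocycle, creating C3 and releasing the C9 alcohol. The precursor is an acyclic 1,1-diarylpropane with C1 and C2 already set: ring A as free 3-hydroxy-2,4-dimethoxyphenyl, the guaiacyl ring and the C9' oxygen both masked as pivalates, and the oxetane on C2.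

Key step: step 13

Remark (numbering and sources): tetralin numbering is used for all intermediates (aryl-bearing carbon C1; arms C9' on C2 and C9 on C3; ring A is the 3-oxy-2,4-dimethoxyphenyl ring that becomes C4a–C8a). Compounds 1, 2, 6, 9 and 16 are taken as commercial.

Remark (precursor design): the guaiacyl phenol is carried as a pivalate, not a sulfonate. The acyloxy group sits meta to that ring's reactive carbon and the ester binds the Lewis acid, so the ring is deactivated, and one hydride step removes both esters at the end. The C9' pivalate is bulky and cannot chelate a monodentate Lewis acid. Only ring A has a free para-hydroxyl.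

**Route**

Step 1
Reactants: 1 oxetan-3-one; 2 benzyl (triphenylphosphoranylidene)acetate
Product: 3 benzyl 2-(oxetan-3-ylidene)acetate
Conditions: CH2Cl2, 0 °C → rt
Reagents that add atoms: none
Why: Wittig olefination with a stabilised ylide proceeds on the strained, unhindered ketone without added base or acid, so the oxetane is not put at risk; no stereocentre is formed.

Step 2
Reactants: 3 benzyl 2-(oxetan-3-ylidene)acetate
Product: 5 triethylammonium 2-(oxetan-3-yl)acetate, via benzyl 2-(oxetan-3-yl)acetate 4 (not isolated)
Conditions: H2 (1 atm), 10% Pd/C, Et3N (1.1 equiv), EtOAc, rt; filter, concentrate below 25 °C, use at once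
Reagents that add atoms: triethylamine, CCN(CC)CC
Why: Heterogeneous hydrogenation saturates the exocyclic alkene (via 4) and hydrogenolyses the benzyl ester, and triethylamine traps the acid as its ammonium salt because free oxetane carboxylic acids tend to isomerise to lactones; the new CH of the symmetric oxetane is not stereogenic.

Step 3
Reactants: 5 triethylammonium 2-(oxetan-3-yl)acetate; 6 (S)-4-benzyloxazolidin-2-one
Product: 8 (S)-4-benzyl-3-[2-(oxetan-3-yl)acetyl]oxazolidin-2-one, via pivalic mixed anhydride 7 (not isolated)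
Conditions: PivCl, Et3N, THF, −20 °C; then 6, LiCl, −20 °C → rt
Reagents that add atoms: none
Why: N-Acylation of the oxazolidinone through the pivalic mixed anhydride (LiCl/Et3N activation) should be regioselective for the unhindered carbonyl and keeps the oxetane away from free acid; no stereocentre is touched.

Step 4
Reactants: 9 vanillin
Product: 10 4-(tert-butyldimethylsilyloxy)-3-methoxybenzaldehyde
Conditions: TBSCl, imidazole, CH2Cl2, rt
Reagents that add atoms: tert-butyldimethylsilyl chloride, CC(C)(C)[Si](C)(C)Cl
Why: Standard silylation of the phenol masks the acidic OH for the boron enolate chemistry and leaves a group that fluoride removes later.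

Step 5
Reactants: 8 (S)-4-benzyl-3-[2-(oxetan-3-yl)acetyl]oxazolidin-2-one; 10 4-(tert-butyldimethylsilyloxy)-3-methoxybenzaldehyde
Product: 12 (4S)-4-benzyl-3-[(2S,3S)-3-[4-(tert-butyldimethylsilyloxy)-3-methoxyphenyl]-3-hydroxy-2-(oxetan-3-yl)propanoyl]oxazolidin-2-one, via dibutylboron Z-enolate 11 (not isolated)
Conditions: i-Pr2NEt, Bu2BOTf (1.1 equiv), CH2Cl2, −78 → 0 °C; 10, −78 → 0 °C; pH 7 buffer, MeOH, H2O2, 0 °C
Reagents that add atoms: none
Why: Evans syn aldol reaction: the Z dibutylboron enolate reacts through a closed Zimmerman–Traxler chair with the auxiliary carbonyl turned away, so the aldehyde takes the enolate face opposite the benzyl group and the α-carbon (later C2) is set as 2S, while the syn 3S carbinol centre is only a handle that is erased in step 11.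

Step 6
Reactants: 12 aldol adduct
Product: 13 (1S,2R)-1-[4-(tert-butyldimethylsilyloxy)-3-methoxyphenyl]-2-(oxetan-3-yl)propane-1,3-diol
Conditions: LiBH4, MeOH (1 equiv), THF, 0 °C
Reagents that add atoms: none
Why: Reductive cleavage of the N-acyl oxazolidinone with LiBH4 (hydride attack on the exocyclic, lithium-chelated carbonyl) gives the primary alcohol and returns the auxiliary without touching the two stereocentres, the oxetane or the aryl silyl ether.

Step 7
Reactants: 13 diol
Product: 14 (1S,2R)-1-[4-(tert-butyldimethylsilyloxy)-3-methoxyphenyl]-2-(oxetan-3-yl)propane-1,3-diyl bis(2,2-dimethylpropanoate)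
Conditions: PivCl (4 equiv), Et3N, DMAP, CH2Cl2, 0 → 35 °C
Reagents that add atoms: pivaloyl chloride, CC(C)(C)C(=O)Cl
Why: DMAP-catalysed acylation esterifies both hydroxyls, which installs the C9' protecting group and, at the benzylic position, the leaving group for quinone methide formation, with no change at either stereocentre.

Step 8
Reactants: 14 bis-pivalate
Product: 15 (1S,2R)-1-(4-hydroxy-3-methoxyphenyl)-2-(oxetan-3-yl)propane-1,3-diyl bis(2,2-dimethylpropanoate)
Conditions: TBAF, AcOH (1.5 equiv), THF, 0 °C; used crude
Reagents that add atoms: none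
Why: Fluoride cleaves the aryl silyl ether and the acetic acid buffer keeps the product as the neutral phenol, so that the p-hydroxybenzyl pivalate does not eliminate before the organometallic step.

Step 9
Reactants: 16 2,6-dimethoxyphenol
Product: 17 2-(benzyloxy)-1,3-dimethoxybenzene
Conditions: BnBr, K2CO3, DMF, 60 °C
Reagents that add atoms: benzyl bromide, BrCc1ccccc1
Why: Williamson etherification of the phenoxide protects the central oxygen with a group that hydrogenolysis removes.

Step 10
Reactants: 17 2-(benzyloxy)-1,3-dimethoxybenzene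
Product: 18 3-(benzyloxy)-1-bromo-2,4-dimethoxybenzene
Conditions: NBS (1.0 equiv), MeCN, 0 °C → rt
Reagents that add atoms: N-bromosuccinimide, O=C1CCC(=O)N1Br
Why: Electrophilic aromatic bromination should go to C4, para to one methoxy and ortho to the other, because the flanked benzyloxy group is twisted out of conjugation and does not direct to its own para position.

Step 11
Reactants: 15 phenol bis-pivalate; 18 3-(benzyloxy)-1-bromo-2,4-dimethoxybenzene
Product: 22 (2R,3S)-3-[3-(benzyloxy)-2,4-dimethoxyphenyl]-3-[3-methoxy-4-(pivaloyloxy)phenyl]-2-(oxetan-3-yl)propyl pivalate, via arylmagnesium bromide 19 (not isolated), via quinone methide 20 (not isolated), via phenol adduct 21 (not isolated)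
Conditions: 18 (3.5 equiv), Mg, THF, rt; CuBr·SMe2 (10 mol %), then 15, THF, −78 → −20 °C; then PivCl (6 equiv), DMAP (cat.), 0 °C → rt
Reagents that add atoms: pivaloyl chloride, CC(C)(C)C(=O)Cl
Why: The first equivalent of arylmagnesium deprotonates the phenol, the magnesium phenoxide expels the benzylic pivalate to give the p-quinone methide (the carbinol centre is erased), and copper-catalysed 1,6-conjugate addition of the aryl group restores the arene and creates C1 by 1,2-induction: with C2–H eclipsing the exocyclic C=C (allylic strain) the aryl should enter anti to the pivaloyloxymethyl arm, which is the better σ-acceptor and bulkier than the tied-back oxetanyl ring, giving 3S (C1 of the target), before the phenoxide is acylated in the same flask.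

Step 12
Reactants: 22 benzyl ether
Product: 23 (2R,3S)-3-(3-hydroxy-2,4-dimethoxyphenyl)-3-[3-methoxy-4-(pivaloyloxy)phenyl]-2-(oxetan-3-yl)propyl pivalate
Conditions: H2 (1 atm), Pd/C, EtOAc, rt
Reagents that add atoms: none
Why: Hydrogenolysis of the benzyl aryl ether frees the C7 hydroxyl of ring A, while the esters, the oxetane and the doubly benzylic C1–H centre are inert to Pd/C under hydrogen.

Step 13
Reactants: 23 cyclisation precursor
Product: 24 [(1S,2R,3R)-7-hydroxy-3-(hydroxymethyl)-6,8-dimethoxy-1-[3-methoxy-4-(pivaloyloxy)phenyl]-1,2,3,4-tetrahydronaphthalen-2-yl]methyl pivalate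
Conditions: BF3·OEt2 (1.5 equiv), CH2Cl2 (5 mM), −78 → −30 °C; Et3N quench
Reagents that add atoms: none
Why: BF3 binds the oxetane oxygen and ring A, whose C4a is para to the free C7 hydroxyl, attacks one ring CH2 from the backside (SN2-like Friedel–Crafts alkylation); loss of the C4a proton restores the arene and the C9 oxygen is released as the alcohol on work-up. The closest known reaction type is the acid-promoted intramolecular opening and desymmetrisation of 3-substituted oxetanes by tethered nucleophiles, together with Lewis-acid Friedel–Crafts alkylation of arenes by oxetanes and epoxides; strain release makes the primary carbon electrophilic enough. The carbocycle closes 6-exo-tet (C4–C4a forms, the breaking C4–O bond lies outside the new ring). C3 is set by C1 and C2 through a chair-like transition state: backside attack holds the spectator CH2O arm (C9) anti to C4a, i.e. equatorial, and the chair that grows out of the H1/H2-anti rotamer, with the guaiacyl group and the pivaloyloxymethyl arm equatorial, should give the required 3R (2,3-trans) isomer, whereas the competing chair needs that arm axial, gauche to both oxetane carbons and over the BF3-bound oxygen. Two selectivities are needed: the pro-trans CH2 (favoured by the bulky, non-chelating pivalate and a monodentate Lewis acid, opposed by allylic strain between the equatorial guaiacyl group and the C8 methoxy) and ring A over the guaiacyl ring (the latter carries an acyloxy group meta to its reactive carbon and binds BF3 at the ester, the former a para hydroxyl). The C9' pivalate keeps that oxygen from closing a tetrahydrofuran, and high dilution suppresses intermolecular opening by the phenol or the new alcohol.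

Step 14
Reactants: 24 tetralin bis-pivalate
Product: 25 (+)-8-methoxyisolariciresinol, (1S,2R,3R)
Conditions: LiAlH4 (excess), THF, 0 °C → rt; aqueous Rochelle salt, pH 5
Reagents that add atoms: none
Why: Hydride reduction cleaves the aryl and the alkyl pivalate to neopentyl alcohol under non-oxidising conditions and frees the phenol and the C9' alcohol without touching C1, C2 or C3.

**Compound list**

1 | oxetan-3-one | O=C1COC1 | starting material
2 | benzyl (triphenylphosphoranylidene)acetate | O=C(C=P(c1ccccc1)(c1ccccc1)c1ccccc1)OCc1ccccc1 | starting material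
3 | benzyl 2-(oxetan-3-ylidene)acetate | O=C(C=C1COC1)OCc1ccccc1 | intermediate
4 | benzyl 2-(oxetan-3-yl)acetate | O=C(CC1COC1)OCc1ccccc1 | intermediate
5 | triethylammonium 2-(oxetan-3-yl)acetate | CC[NH+](CC)CC.[O-]C(=O)CC1COC1 | intermediate
6 | (S)-4-benzyloxazolidin-2-one | O=C1N[C@@H](Cc2ccccc2)CO1 | starting material
7 | 2-(oxetan-3-yl)acetic pivalic anhydride | CC(C)(C)C(=O)OC(=O)CC1COC1 | intermediate
8 | (S)-4-benzyl-3-[2-(oxetan-3-yl)acetyl]oxazolidin-2-one | O=C(CC1COC1)N1C(=O)OC[C@@H]1Cc1ccccc1 | intermediate
9 | vanillin | COc1cc(C=O)ccc1O | starting material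
10 | 4-(tert-butyldimethylsilyloxy)-3-methoxybenzaldehyde | COc1cc(C=O)ccc1O[Si](C)(C)C(C)(C)C | intermediate
11 | dibutylboron (Z)-enolate of 8 | CCCCB(CCCC)O/C(=C\C1COC1)N1C(=O)OC[C@@H]1Cc1ccccc1 | intermediate
12 | (4S)-4-benzyl-3-[(2S,3S)-3-[4-(tert-butyldimethylsilyloxy)-3-methoxyphenyl]-3-hydroxy-2-(oxetan-3-yl)propanoyl]oxazolidin-2-one | COc1cc([C@@H](O)[C@H](C2COC2)C(=O)N2C(=O)OC[C@@H]2Cc2ccccc2)ccc1O[Si](C)(C)C(C)(C)C | intermediate
13 | (1S,2R)-1-[4-(tert-butyldimethylsilyloxy)-3-methoxyphenyl]-2-(oxetan-3-yl)propane-1,3-diol | COc1cc([C@@H](O)[C@H](C2COC2)CO)ccc1O[Si](C)(C)C(C)(C)C | intermediate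
14 | (1S,2R)-1-[4-(tert-butyldimethylsilyloxy)-3-methoxyphenyl]-2-(oxetan-3-yl)propane-1,3-diyl bis(2,2-dimethylpropanoate) | COc1cc([C@@H](OC(=O)C(C)(C)C)[C@H](C2COC2)COC(=O)C(C)(C)C)ccc1O[Si](C)(C)C(C)(C)C | intermediate
15 | (1S,2R)-1-(4-hydroxy-3-methoxyphenyl)-2-(oxetan-3-yl)propane-1,3-diyl bis(2,2-dimethylpropanoate) | COc1cc([C@@H](OC(=O)C(C)(C)C)[C@H](C2COC2)COC(=O)C(C)(C)C)ccc1O | intermediate
16 | 2,6-dimethoxyphenol | COc1cccc(OC)c1O | starting material
17 | 2-(benzyloxy)-1,3-dimethoxybenzene | COc1cccc(OC)c1OCc1ccccc1 | intermediate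
18 | 3-(benzyloxy)-1-bromo-2,4-dimethoxybenzene | COc1ccc(Br)c(OC)c1OCc1ccccc1 | intermediate
19 | [3-(benzyloxy)-2,4-dimethoxyphenyl]magnesium bromide | COc1ccc([Mg]Br)c(OC)c1OCc1ccccc1 | intermediate
20 | (2R)-3-(3-methoxy-4-oxocyclohexa-2,5-dien-1-ylidene)-2-(oxetan-3-yl)propyl pivalate (quinone methide, alkene geometry not defined) | COC1=CC(=C[C@H](C2COC2)COC(=O)C(C)(C)C)C=CC1=O | intermediate
21 | (2R,3S)-3-[3-(benzyloxy)-2,4-dimethoxyphenyl]-3-(4-hydroxy-3-methoxyphenyl)-2-(oxetan-3-yl)propyl pivalate (formed as its magnesium phenoxide) | COc1cc([C@@H](c2ccc(OC)c(OCc3ccccc3)c2OC)[C@@H](COC(=O)C(C)(C)C)C2COC2)ccc1O | intermediate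
22 | (2R,3S)-3-[3-(benzyloxy)-2,4-dimethoxyphenyl]-3-[3-methoxy-4-(pivaloyloxy)phenyl]-2-(oxetan-3-yl)propyl pivalate | COc1cc([C@@H](c2ccc(OC)c(OCc3ccccc3)c2OC)[C@@H](COC(=O)C(C)(C)C)C2COC2)ccc1OC(=O)C(C)(C)C | intermediate
23 | (2R,3S)-3-(3-hydroxy-2,4-dimethoxyphenyl)-3-[3-methoxy-4-(pivaloyloxy)phenyl]-2-(oxetan-3-yl)propyl pivalate | COc1cc([C@@H](c2ccc(OC)c(O)c2OC)[C@@H](COC(=O)C(C)(C)C)C2COC2)ccc1OC(=O)C(C)(C)C | intermediate
24 | [(1S,2R,3R)-7-hydroxy-3-(hydroxymethyl)-6,8-dimethoxy-1-[3-methoxy-4-(pivaloyloxy)phenyl]-1,2,3,4-tetrahydronaphthalen-2-yl]methyl pivalate | COc1cc([C@H]2c3c(cc(OC)c(O)c3OC)C[C@@H](CO)[C@@H]2COC(=O)C(C)(C)C)ccc1OC(=O)C(C)(C)C | intermediate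
25 | (+)-8-methoxyisolariciresinol, (1S,2R,3R) | COc1cc([C@H]2c3c(cc(OC)c(O)c3OC)C[C@@H](CO)[C@@H]2CO)ccc1O | target

**Totals**

Total step count: 14. Longest linear sequence: 11 steps (1, 2, 3, 5, 6, 7, 8, 11, 12, 13, 14).

**Steps most likely to fail**

1. Step 13. The arene may attack the other diastereotopic CH2. The chair with the guaiacyl group and the C2 arm axial escapes the allylic strain against the C8 methoxy and would lead to the 3-epimer; a twisted transition state is also possible, so selectivity at C3 may be low or reversed. Intermolecular opening is the second failure mode. Fallback, from 22 back to 24: the oxetane is opened by bromide under catalyst control instead of by the arene. TMSBr with a chiral squaramide hydrogen-bond-donor catalyst (t-BuOMe, −78 °C, using the catalyst enantiomer that sends bromide to the CH2 destined to become C4) should give the bromohydrin trimethylsilyl ether F1. Brief methanolysis (MeOH, PPTS) gives the bromo alcohol F2, and hydrogenolysis (H2, Pd/C, EtOAc, no base) gives the bromo alcohol phenol F3. Potassium tert-butoxide (1.0 equiv, t-BuOH/THF) then closes C4–C4a by intramolecular para C-alkylation of the phenoxide, whose ortho positions are both blocked by methoxy groups. This closure is stereospecific, no longer has to choose a CH2, and delivers 24.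

2. Step 11. Facial selectivity of the 1,6-addition rests on 1,2-induction between two C2 substituents of similar size, so the aryl group may enter the wrong face or both faces. The quinone methide may also isomerise to the styrene before it is trapped. Fallback, from 21 (isolated by quenching with NH4Cl instead of pivaloyl chloride) back to 22: C1 is re-set by letting hydrogen, not the aryl group, arrive last. Oxidation of the p-(diarylmethyl)phenol (Ag2O, CH2Cl2, rt) gives the diaryl quinone methide F4. 1,6-Reduction (NaBH4, THF/MeOH, −78 °C, or L-Selectride as the bulkier hydride) should put hydride on the face that the aryl group had used, which inverts C1. This helps if the aryl addition is selective for the wrong face; if it is unselective, the hydride step gives a second, differently biased attempt. Pivaloylation (PivCl, Et3N, DMAP) then gives 22.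

3. Step 3. The carboxylate or its mixed anhydride may be attacked by the oxetane oxygen, which isomerises the material to a γ-lactone during concentration or activation. Fallback, from 6 and 1 back to 8: the imide is assembled before the oxetane meets any carboxyl derivative. N-Acylation of 6 (n-BuLi, bromoacetyl bromide, THF, −78 °C) gives the bromoacetyl imide F5. Arbuzov reaction with triethyl phosphite (neat, 90 °C) gives the phosphonate F6. Horner–Wadsworth–Emmons olefination of 1 (LiCl, i-Pr2NEt, MeCN, rt) gives the oxetan-3-ylidene imide F7, and hydrogenation (H2, Pd/C, EtOAc) gives 8.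

**Further compounds**

F1 | step 13 | (2R,3S)-3-[3-(benzyloxy)-2,4-dimethoxyphenyl]-2-[(2R)-1-bromo-3-(trimethylsilyloxy)propan-2-yl]-3-[3-methoxy-4-(pivaloyloxy)phenyl]propyl pivalate | BrC[C@@H](CO[Si](C)(C)C)[C@H](COC(=O)C(C)(C)C)[C@H](c1ccc(OC)c(OCc2ccccc2)c1OC)c1ccc(OC(=O)C(C)(C)C)c(OC)c1
F2 | step 13 | (2R,3S)-3-[3-(benzyloxy)-2,4-dimethoxyphenyl]-2-[(2R)-1-bromo-3-hydroxypropan-2-yl]-3-[3-methoxy-4-(pivaloyloxy)phenyl]propyl pivalate | BrC[C@@H](CO)[C@H](COC(=O)C(C)(C)C)[C@H](c1ccc(OC)c(OCc2ccccc2)c1OC)c1ccc(OC(=O)C(C)(C)C)c(OC)c1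
F3 | step 13 | (2R,3S)-2-[(2R)-1-bromo-3-hydroxypropan-2-yl]-3-(3-hydroxy-2,4-dimethoxyphenyl)-3-[3-methoxy-4-(pivaloyloxy)phenyl]propyl pivalate | BrC[C@@H](CO)[C@H](COC(=O)C(C)(C)C)[C@H](c1ccc(OC)c(O)c1OC)c1ccc(OC(=O)C(C)(C)C)c(OC)c1
F4 | step 11 | (2S)-3-[3-(benzyloxy)-2,4-dimethoxyphenyl]-3-(3-methoxy-4-oxocyclohexa-2,5-dien-1-ylidene)-2-(oxetan-3-yl)propyl pivalate | COC1=CC(=C(c2ccc(OC)c(OCc3ccccc3)c2OC)[C@H](C2COC2)COC(=O)C(C)(C)C)C=CC1=O
F5 | step 3 | (S)-4-benzyl-3-(2-bromoacetyl)oxazolidin-2-one | O=C(CBr)N1C(=O)OC[C@@H]1Cc1ccccc1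
F6 | step 3 | diethyl {2-[(4S)-4-benzyl-2-oxooxazolidin-3-yl]-2-oxoethyl}phosphonate | CCOP(=O)(CC(=O)N1C(=O)OC[C@@H]1Cc1ccccc1)OCC
F7 | step 3 | (S)-4-benzyl-3-[2-(oxetan-3-ylidene)acetyl]oxazolidin-2-one | O=C(C=C1COC1)N1C(=O)OC[C@@H]1Cc1ccccc1
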